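I decided to follow one molecule of the fed partner and ask how long it had stood in the flask.

the same everywhere: gas 1.5 mM (held)

| run | electrophile | nucleophile | remark | time |
|---|---|---|---|---|
| epsilon | 10 mM | 1 equiv | run made earlier |  |
| theta | 20 mM | 1 equiv | run made earlier |  |
| elm | 10 mM | 1.00 equiv (fed, over 4.0 h) | all else is in the flask from the start; the feed brings no volume worth counting | 5.0 h |
| larch | 10 mM (fed, over 4.0 h) | 1.00 equiv | all else is in the flask from the start; the feed brings no volume worth counting | 5.0 h |
| oak | 10 mM | 1.00 equiv | everything together at the start | 5.0 h |

- epsilon (time / h: target / %): 0.250: 36.3; 0.417: 46.8; 0.833: 61.0; 1.50: 72.4; 3.00: 81.8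
- theta (time / min: target / %): 6.00: 31.2; 12.0: 42.1; 20.0: 49.5; 25.0: 53.5; 30.0: 56.0

(standard deviation of a reading: 0.5 percentage points)

- the earlier runs were read with a standard deviation of 0.5 percentage points
- at the start none of the gas is in solution

* the flask that comes out highest in amount of target, in percent of the electrophile charged, or "all alike" when all lie within 1.5 percentage points (elm / larch / oak / all alike)
* target at the end, in percent of the electrophile charged, elm
* target at the end, in percent of the electrophile charged, larch
* target at the end, in percent of the electrophile charged, oak

A steady feed brings molecules evenly, so at the end the fed partner's mean residence time is the end time less half the feed time, 3.00 h; I called this the mean age. My plan was to read epsilon, which has the same charges, at that age.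

I went through the inputs in turn. The gas level is the same in epsilon and the recipes, so I did not need it. The feed time can be loose, because epsilon gained 9.4 percentage points over its last 1.50 h and an error in the feed time is halved in the age. I wanted the nucleophile charge exact: epsilon holds 1 equiv and the recipes 1.00 equiv, and my reading of epsilon stands on that match.

The mean age coincides with epsilon's last reading, so I expected about 81.8% for elm and larch alike. For oak I continued epsilon's odds, target over electrophile left. They rose from 2.62 to 4.49, which is 1.25 /h. That gives odds of 6.99 at 5.0 h, or 87.5%.

The forecast named oak, with 78% for elm, 78% for larch and 87% for oak, and said “The rate law looks symmetric in the two partners”. Its figures for the fed flasks lie below mine.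

    electrophile + nucleophile → acid set free + target (k = 4.80 /M/min)
    nucleophile + acid set free ⇌ protonated nucleophile, settled at all times (K = 6.20 × 10⁵ /M)
    acid set free + free base ⇌ salt of the base, settled at all times (K = 3.30 × 10⁶ /M)
    acid set free → by-product carried off (k = 0.00370 /min)
    gas ⇌ free base, rate k5*(csat - [free base]) (kL = 0.130 /min)

Oak came out highest at 88.5%, against 79.3% for elm and 79.4% for larch. Over the first 4.0 h, mean c(electrophile) was 6.56 mM in elm and 1.49 mM in larch, yet elm ended with 20.7% of its electrophile left and larch with 20.6%. At the mean age of 3.00 h, elm stood 2.5 points below epsilon's reading, and larch, with the same mean age, stood 2.4 points below it.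

The data stem from a simulated flask for substances that don't exist, noise included.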